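**Retrosynthetic overview**

- Target 13 comes from 12 by hydrogenolysis of two benzyl ethers; 12 is the C3 ester of 5,7‑di‑O‑benzylpinobanksin 10 with acid 11.
- 10 comes from the 3,4‑cis diol 9 by oxidation of the benzylic C4 carbinol only; 9 comes from flav‑3‑ene 8 by syn‑dihydroxylation anti to the C2 phenyl.
- The route rests on the C3–C4 bond of ring C, which joins the ester‑bearing C3 to the C4 carbonyl carbon on ring A: written as the C3=C4 alkene of a 2‑phenyl‑2H‑chromene it is a metathesis product (8 from diene 7) and later takes up both oxygens.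
- 7 comes from aldehyde 6 by Wittig methylenation; 6 comes from phenol 2 and carbonate 4 by iridium‑catalysed branched allylic etherification, which sets C2; 2 comes from 1 and 4 from 3.
- Ring order: ring A arrives with 1, the phenyl ring B with 3, and ring C is the only ring built (step 5).

Key step: step 5

Assumption: the (Sa,Sc,Sc)‑phosphoramidite is taken as the ligand enantiomer that leads to the (1S)‑ether; if the sense of induction proves opposite, its antipode is used and nothing else changes.

**Route**

Step 1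
Reactants: 1 2,4,6‑trihydroxybenzaldehyde
Product: 2 2,4‑bis(benzyloxy)‑6‑hydroxybenzaldehyde
Conditions: BnBr (2.05 equiv), K2CO3 (2.1 equiv), DMF, 0 °C to rt
Reagents that add atoms: benzyl bromide, BrCc1ccccc1
Why: Williamson etherification in which the 4‑OH and one ortho OH are alkylated, while the remaining ortho hydroxyl, hydrogen‑bonded to the formyl oxygen, is the least nucleophilic and should stay free when the halide is limited to two equivalents.

Step 2
Reactants: 3 cinnamyl alcohol
Product: 4 methyl (2E)‑3‑phenylprop‑2‑en‑1‑yl carbonate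
Conditions: ClCO2Me (1.2 equiv), pyridine (1.5 equiv), CH2Cl2, 0 °C
Reagents that add atoms: methyl chloroformate, COC(Cl)=O
Why: O‑acylation of a primary allylic alcohol with a chloroformate, which leaves the E‑alkene untouched.

Step 3
Reactants: 2 2,4‑bis(benzyloxy)‑6‑hydroxybenzaldehyde; 4 methyl (2E)‑3‑phenylprop‑2‑en‑1‑yl carbonate
Product: 6 2,4‑bis(benzyloxy)‑6‑{[(1S)‑1‑phenylprop‑2‑en‑1‑yl]oxy}benzaldehyde, via sodium aryloxide 5 (not isolated)
Conditions: NaH (1.0 equiv), THF, 0 °C; then 4 (1.3 equiv), [Ir(cod)Cl]2 (2 mol%), (Sa,Sc,Sc)‑O,O'‑(1,1'‑binaphthalene‑2,2'‑diyl)‑N,N‑bis(1‑phenylethyl)phosphoramidite (4 mol%; catalyst pre‑activated with n‑PrNH2, volatiles removed), THF, rt to 50 °C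
Reagents that add atoms: none
Why: Iridium‑catalysed asymmetric allylic etherification of an alkali aryloxide, in which ionisation of the carbonate gives a cinnamyl η3‑allyl complex of the cyclometalated iridium phosphoramidite, the aryloxide attacks the phenyl‑bearing terminus (branched product), and the chiral ligand fixes the face of attack and so sets the (1S) centre that becomes C2.

Step 4
Reactants: 6 2,4‑bis(benzyloxy)‑6‑{[(1S)‑1‑phenylprop‑2‑en‑1‑yl]oxy}benzaldehyde
Product: 7 1,5‑bis(benzyloxy)‑2‑ethenyl‑3‑{[(1S)‑1‑phenylprop‑2‑en‑1‑yl]oxy}benzene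
Conditions: MePPh3Br (1.5 equiv), KOtBu (1.4 equiv), THF, 0 °C; then 6, 0 °C to rt
Reagents that add atoms: methyltriphenylphosphonium bromide, [Br-].C[P+](c1ccccc1)(c1ccccc1)c1ccccc1
Why: Wittig methylenation of an aryl aldehyde; because the phosphonium salt is kept in slight excess over the base, no free strong base remains, so the benzylic allylic ether C–H is not deprotonated and the (1S) centre is retained.

Step 5
Reactants: 7 1,5‑bis(benzyloxy)‑2‑ethenyl‑3‑{[(1S)‑1‑phenylprop‑2‑en‑1‑yl]oxy}benzene
Product: 8 (2S)‑5,7‑bis(benzyloxy)‑2‑phenyl‑2H‑chromene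
Conditions: second‑generation Grubbs catalyst (H2IMes)(PCy3)Cl2Ru=CHPh (5 mol%), 1,4‑benzoquinone (10 mol%), CH2Cl2 (0.01 M), 40 °C, argon, dark
Reagents that add atoms: none
Why: Ring‑closing olefin metathesis by [2+2] and retro‑[2+2] steps: the ruthenium benzylidene exchanges with the terminal alkene of the allyl ether, the new alkylidene at the future C3 adds across the ortho‑vinyl group, and the ruthenacyclobutane opens to the C3=C4 double bond and a ruthenium methylidene that carries the chain and releases ethylene. The closest known reaction is the metathesis of 2‑vinylaryl allyl ethers to 2H‑chromenes. Ring C closes as a six‑membered ring by intramolecular alkylidene–alkene metathesis between two alkene termini held ortho to each other on ring A. No stereocentre is formed; the centre set in step 3 lies outside the reacting carbons and is carried over unchanged as C2 (descriptor S in the chromene, the same spatial arrangement as 2R in the target). The step needs ring closure to win over intermolecular cross‑metathesis and the product to escape double‑bond migration or ring opening: the ortho placement of the alkenes and high dilution should secure the first, and benzoquinone as a trap for ruthenium hydrides, a neutral medium, moderate temperature and exclusion of light the second.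

Step 6
Reactants: 8 (2S)‑5,7‑bis(benzyloxy)‑2‑phenyl‑2H‑chromene
Product: 9 (2R,3S,4S)‑5,7‑bis(benzyloxy)‑2‑phenyl‑3,4‑dihydro‑2H‑chromene‑3,4‑diol
Conditions: OsO4 (2 mol%), NMO (1.5 equiv), acetone/H2O 9:1, 0 °C to rt; aqueous Na2SO3 work‑up
Reagents that add atoms: osmium tetroxide, O=[Os](=O)(=O)=O; N‑methylmorpholine N‑oxide, C[N+]1([O-])CCOCC1; water, O
Why: Catalytic OsO4/NMO syn‑dihydroxylation in which the [3+2] addition should occur on the face of C3=C4 opposite the neighbouring C2 phenyl group, setting C3 (S, oxygen trans to phenyl) and C4 (S, oxygen cis to that on C3) relative to the existing C2 centre, whose descriptor becomes R only because C3 now outranks phenyl.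

Step 7
Reactants: 9 (2R,3S,4S)‑5,7‑bis(benzyloxy)‑2‑phenyl‑3,4‑dihydro‑2H‑chromene‑3,4‑diol
Product: 10 (2R,3R)‑5,7‑bis(benzyloxy)‑3‑hydroxy‑2‑phenyl‑2,3‑dihydro‑4H‑chromen‑4‑one
Conditions: DDQ (1.2 equiv), dry 1,4‑dioxane, rt
Reagents that add atoms: none
Why: Chemoselective DDQ oxidation of an activated benzylic alcohol, in which hydride loss from C4 gives a cation stabilised by the C4 hydroxyl and the three oxygen donors of ring A (O1, 5‑OBn, 7‑OBn), whereas the aliphatic C3 carbinol and the benzyl ethers lack such activation; no stereocentre is formed, 2,3‑trans is also the more stable arrangement beside the new ketone, and C3 is now R only because the C4 carbonyl carbon outranks C2.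

Step 8
Reactants: 10 (2R,3R)‑5,7‑bis(benzyloxy)‑3‑hydroxy‑2‑phenyl‑2,3‑dihydro‑4H‑chromen‑4‑one; 11 (2R)‑2‑methylbutanoic acid
Product: 12 (2R,3R)‑5,7‑bis(benzyloxy)‑4‑oxo‑2‑phenyl‑3,4‑dihydro‑2H‑chromen‑3‑yl (2R)‑2‑methylbutanoate
Conditions: 11 (1.5 equiv), DCC (1.5 equiv), DMAP (0.1 equiv), CH2Cl2, 0 °C to rt, argon
Reagents that add atoms: none
Why: Steglich esterification of the secondary α‑ketol hydroxyl; the weakly acidic α‑hydrogen of the 2‑methylbutanoyl unit and the small amount of DMAP should leave the (R) centre of the acid and C2/C3 of the flavanone unchanged.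

Step 9
Reactants: 12 (2R,3R)‑5,7‑bis(benzyloxy)‑4‑oxo‑2‑phenyl‑3,4‑dihydro‑2H‑chromen‑3‑yl (2R)‑2‑methylbutanoate
Product: 13 (2R,3R)‑5,7‑dihydroxy‑4‑oxo‑2‑phenyl‑3,4‑dihydro‑2H‑chromen‑3‑yl (2R)‑2‑methylbutanoate
Conditions: H2 (1 atm), 10% Pd/C, EtOAc, rt, stopped after uptake of two equivalents
Reagents that add atoms: none
Why: Hydrogenolysis of the two aryl benzyl ethers; under these mild conditions the ester, the ring‑A‑conjugated ketone and the cyclic C2–O1 bond of the flavanone are expected to survive, so all three stereocentres are kept.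

**Compound list**

1 | 2,4,6‑trihydroxybenzaldehyde | O=Cc1c(O)cc(O)cc1O | starting material
2 | 2,4‑bis(benzyloxy)‑6‑hydroxybenzaldehyde | O=Cc1c(O)cc(OCc2ccccc2)cc1OCc1ccccc1 | intermediate
3 | cinnamyl alcohol, (2E)‑3‑phenylprop‑2‑en‑1‑ol | OC/C=C/c1ccccc1 | starting material
4 | methyl (2E)‑3‑phenylprop‑2‑en‑1‑yl carbonate | COC(=O)OC/C=C/c1ccccc1 | intermediate
5 | sodium 3,5‑bis(benzyloxy)‑2‑formylphenolate | [Na+].[O-]c1cc(OCc2ccccc2)cc(OCc2ccccc2)c1C=O | intermediate (not isolated)
6 | 2,4‑bis(benzyloxy)‑6‑{[(1S)‑1‑phenylprop‑2‑en‑1‑yl]oxy}benzaldehyde | O=Cc1c(OCc2ccccc2)cc(OCc2ccccc2)cc1O[C@@H](C=C)c1ccccc1 | intermediate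
7 | 1,5‑bis(benzyloxy)‑2‑ethenyl‑3‑{[(1S)‑1‑phenylprop‑2‑en‑1‑yl]oxy}benzene | C=Cc1c(OCc2ccccc2)cc(OCc2ccccc2)cc1O[C@@H](C=C)c1ccccc1 | intermediate
8 | (2S)‑5,7‑bis(benzyloxy)‑2‑phenyl‑2H‑chromene | C1=Cc2c(OCc3ccccc3)cc(OCc3ccccc3)cc2O[C@@H]1c1ccccc1 | intermediate
9 | (2R,3S,4S)‑5,7‑bis(benzyloxy)‑2‑phenyl‑3,4‑dihydro‑2H‑chromene‑3,4‑diol (2,3‑trans‑3,4‑cis) | O[C@H]1[C@@H](O)c2c(OCc3ccccc3)cc(OCc3ccccc3)cc2O[C@@H]1c1ccccc1 | intermediate
10 | (2R,3R)‑5,7‑bis(benzyloxy)‑3‑hydroxy‑2‑phenyl‑2,3‑dihydro‑4H‑chromen‑4‑one | O[C@H]1C(=O)c2c(OCc3ccccc3)cc(OCc3ccccc3)cc2O[C@@H]1c1ccccc1 | intermediate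
11 | (2R)‑2‑methylbutanoic acid | CC[C@@H](C)C(=O)O | starting material
12 | (2R,3R)‑5,7‑bis(benzyloxy)‑4‑oxo‑2‑phenyl‑3,4‑dihydro‑2H‑chromen‑3‑yl (2R)‑2‑methylbutanoate | CC[C@@H](C)C(=O)O[C@H]1C(=O)c2c(OCc3ccccc3)cc(OCc3ccccc3)cc2O[C@@H]1c1ccccc1 | intermediate
13 | (2R,3R)‑5,7‑dihydroxy‑4‑oxo‑2‑phenyl‑3,4‑dihydro‑2H‑chromen‑3‑yl (2R)‑2‑methylbutanoate | CC[C@@H](C)C(=O)O[C@H]1C(=O)c2c(O)cc(O)cc2O[C@@H]1c1ccccc1 | target

**Step count and risks**

Total step count: 9. Longest linear sequence: 8 steps (1 → 2 → 6 → 7 → 8 → 9 → 10 → 12 → 13); step 2 is a one‑step side branch.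

Steps most likely to fail:

Step 3. The aryloxide is chelated to sodium through the formyl group and conjugated with it, so its attack on the allyliridium intermediate may be slow. Being a fair leaving group, it may also let the branched ether re‑ionise, which would erode the branched‑to‑linear ratio and the enantiomeric purity. The fallback sets out from 2 and changes the nucleophile. Methylenation of 2 with an excess of the ylide (MePPh3Br/KOtBu, 3 equiv, the first equivalent being consumed by the phenol) should give 3,5‑bis(benzyloxy)‑2‑ethenylphenol F1. Its salt formed with NaH, sodium 3,5‑bis(benzyloxy)‑2‑ethenylphenolate F2, is a non‑chelating and more electron‑rich aryloxide. Etherification of this salt with 4 under the same iridium catalysis would give diene 7 directly, so the route is rejoined at 7 and steps 3 and 4 are replaced; F1 is acid‑sensitive and would be used at once.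

Step 5. Ring closure may be slow at the twisted, doubly ortho‑substituted styrene. The catalyst may rest as a chelated ortho‑alkoxybenzylidene or be lost through the short‑lived ruthenium methylidene, and the ruthenium hydrides formed on its decay may move the double bond towards the 4H‑chromene, which would destroy C2. The fallback sets out from 6. Wittig reaction with ethyltriphenylphosphonium bromide/KOtBu should give 1,5‑bis(benzyloxy)‑3‑{[(1S)‑1‑phenylprop‑2‑en‑1‑yl]oxy}‑2‑[(1Z)‑prop‑1‑en‑1‑yl]benzene F3 (mainly Z; the E isomer would serve equally). In its metathesis the catalyst can load only on the allyl ether alkene, and ring closure expels propene, so the chain carrier is the longer‑lived ruthenium ethylidene. The product is 8, where the route is rejoined.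

Step 7. In the preferred half‑chair the C4 hydroxyl is pseudo‑axial and the C4–H bond lies near the plane of ring A, so hydride transfer to DDQ may be slow. Long exposure may then ionise the C4–OH or dehydrogenate the product further towards the flavonol. The fallback sets out from 9 and removes the need for a chemoselective oxidant. The equatorial C3 hydroxyl, less hindered than the pseudo‑axial C4 hydroxyl flanked by the 5‑benzyloxy group, would be esterified first with 11 (1.0 equiv, DCC, catalytic DMAP, CH2Cl2, −20 °C). This should give (2R,3S,4S)‑5,7‑bis(benzyloxy)‑4‑hydroxy‑2‑phenyl‑3,4‑dihydro‑2H‑chromen‑3‑yl (2R)‑2‑methylbutanoate F4. The one remaining carbinol is then oxidised with Dess–Martin periodinane buffered with NaHCO3 in CH2Cl2, which gives 12; the route is rejoined there and steps 7 and 8 are replaced.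

Further compounds
F1 | step 3 | 3,5‑bis(benzyloxy)‑2‑ethenylphenol | C=Cc1c(O)cc(OCc2ccccc2)cc1OCc1ccccc1
F2 | step 3 | sodium 3,5‑bis(benzyloxy)‑2‑ethenylphenolate | [Na+].[O-]c1cc(OCc2ccccc2)cc(OCc2ccccc2)c1C=C
F3 | step 5 | 1,5‑bis(benzyloxy)‑3‑{[(1S)‑1‑phenylprop‑2‑en‑1‑yl]oxy}‑2‑[(1Z)‑prop‑1‑en‑1‑yl]benzene | C/C=C\c1c(OCc2ccccc2)cc(OCc2ccccc2)cc1O[C@@H](C=C)c1ccccc1
F4 | step 7 | (2R,3S,4S)‑5,7‑bis(benzyloxy)‑4‑hydroxy‑2‑phenyl‑3,4‑dihydro‑2H‑chromen‑3‑yl (2R)‑2‑methylbutanoate | CC[C@@H](C)C(=O)O[C@H]1[C@@H](O)c2c(OCc3ccccc3)cc(OCc3ccccc3)cc2O[C@@H]1c1ccccc1
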